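The plan rests on cutting the seven-membered ring between C8, the ring carbon that carries the exocyclic methylene, and C9, the neighbouring secondary carbinol carbon (daucane numbering). This 2-methylenecycloalkanol unit is the retron of an intramolecular Nozaki–Hiyama–Kishi reaction, which in one operation closes the cycloheptane onto a finished cyclopentane, leaves the exocyclic alkene in place and sets the C9 carbinol. The precursor is a trans-1,2-disubstituted cyclopentane: a 2-iodoallyl carbinol arm, already esterified with protected vanillic acid, on C5, and an acetaldehyde arm on the quaternary C1. It is assembled by asymmetric conjugate addition, anti aldol and isopropyl addition.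

Key step: step 9

Remark: daucane numbering is used throughout (C1 quaternary methyl-bearing carbon, C4 isopropyl carbinol, C5 ring-fusion CH, C6 ester-bearing carbinol, C7 CH2, C8 methylene-bearing carbon, C9 secondary carbinol, C10 CH2); "alpha" is the face of H-5. In step 2 the ligand enantiomer is assumed to be the one that gives the (R) quaternary centre.

Step 1
Reactants: 1 3-ethoxycyclopent-2-en-1-one
Product: 3 3-(prop-2-en-1-yl)cyclopent-2-en-1-one, via bromomagnesium alkoxide 2 (not isolated)
Conditions: allylmagnesium bromide, Et2O, 0 °C; then cold 1 M HCl, short contact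
Reagents that add atoms: allylmagnesium bromide C=CC[Mg]Br
Why: Stork–Danheiser sequence, in which 1,2-addition of the Grignard reagent to the vinylogous ester and acid-promoted loss of ethanol transpose the enone; no stereocentre is formed.

Step 2
Reactants: 3 3-(prop-2-en-1-yl)cyclopent-2-en-1-one
Product: 5 triethyl{[(3R)-3-methyl-3-(prop-2-en-1-yl)cyclopent-1-en-1-yl]oxy}silane, via dimethylaluminium enolate 4 (not isolated)
Conditions: Me3Al, Cu(OTf)2 (5 mol%), chiral sulfonate-bearing N-heterocyclic carbene ligand (5 mol%), THF, −78 °C; then Et3SiOTf, −78 to 0 °C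
Reagents that add atoms: trimethylaluminium C[Al](C)C; triethylsilyl trifluoromethanesulfonate CC[Si](CC)(CC)OS(=O)(=O)C(F)(F)F
Why: copper-catalysed asymmetric conjugate addition of a trialkylaluminium to a 3-substituted cyclopentenone, in which the chiral ligand selects the enone face and so sets the C1 quaternary centre, while O-silylation of the aluminium enolate fixes the enolate regiochemistry towards C5.

Step 3
Reactants: 6 but-3-yn-1-ol
Product: 7 3-iodobut-3-en-1-ol
Conditions: NaI, Me3SiCl, H2O, MeCN, rt
Reagents that add atoms: sodium iodide [Na+].[I-]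
Why: Markovnikov hydroiodination of the terminal alkyne by hydrogen iodide generated in situ should give the 2-iodoalkene; no stereocentre is formed.

Step 4
Reactants: 7 3-iodobut-3-en-1-ol
Product: 8 3-iodobut-3-enal
Conditions: Dess–Martin periodinane, NaHCO3, CH2Cl2, 0 °C; used at once as a solution
Reagents that add atoms: none
Why: Dess–Martin oxidation of the primary alcohol under buffered, non-basic conditions should avoid migration of the double bond into conjugation.

Step 5
Reactants: 5 triethyl{[(3R)-3-methyl-3-(prop-2-en-1-yl)cyclopent-1-en-1-yl]oxy}silane; 8 3-iodobut-3-enal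
Product: 11 (2S,3R)-2-[(1S)-1-hydroxy-3-iodobut-3-en-1-yl]-3-methyl-3-(prop-2-en-1-yl)cyclopentan-1-one, via lithium enolate 9 (not isolated), via chlorozinc enolate 10 (not isolated)
Conditions: MeLi, THF, 0 °C to rt; ZnCl2, −78 °C; then 8, −78 °C; aq. NH4Cl
Reagents that add atoms: none
Why: directed aldol addition of a regiodefined zinc enolate through a closed chair (Zimmerman–Traxler) transition state, in which the ring (E)-enolate gives the anti C5/C6 relationship and the aldehyde should approach C5 on the face opposite the larger allyl group of C1 (cis to methyl), as is usual for 3-alkyl-3-methylcyclopentanone enolates.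

Step 6
Reactants: 11 (2S,3R)-2-[(1S)-1-hydroxy-3-iodobut-3-en-1-yl]-3-methyl-3-(prop-2-en-1-yl)cyclopentan-1-one
Product: 12 (1R,2S,3R)-2-[(1S)-1-hydroxy-3-iodobut-3-en-1-yl]-3-methyl-1-(propan-2-yl)-3-(prop-2-en-1-yl)cyclopentan-1-ol
Conditions: iPrMgCl (excess), anhydrous CeCl3, THF, −78 to −20 °C; aq. NH4Cl
Reagents that add atoms: isopropylmagnesium chloride CC(C)[Mg]Cl
Why: organocerium 1,2-addition to a hindered, enolisable ketone, in which the reagent should attack C4 on the face opposite the C5 side chain and so place the new hydroxyl cis to that chain and to the C1 methyl (4R).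

Step 7
Reactants: 12 (1R,2S,3R)-2-[(1S)-1-hydroxy-3-iodobut-3-en-1-yl]-3-methyl-1-(propan-2-yl)-3-(prop-2-en-1-yl)cyclopentan-1-ol; 13 4-(acetyloxy)-3-methoxybenzoic acid
Product: 14 (1S)-1-[(1S,2R,5R)-2-hydroxy-5-methyl-2-(propan-2-yl)-5-(prop-2-en-1-yl)cyclopentyl]-3-iodobut-3-en-1-yl 4-(acetyloxy)-3-methoxybenzoate
Conditions: EDC·HCl, DMAP (cat.), CH2Cl2, rt
Reagents that add atoms: none
Why: Steglich esterification, in which only the secondary C6 hydroxyl should be acylated because the tertiary C4 hydroxyl is too hindered; no stereocentre is touched.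

Step 8
Reactants: 14 (1S)-1-[(1S,2R,5R)-2-hydroxy-5-methyl-2-(propan-2-yl)-5-(prop-2-en-1-yl)cyclopentyl]-3-iodobut-3-en-1-yl 4-(acetyloxy)-3-methoxybenzoate
Product: 16 (1S)-1-[(1S,2R,5R)-2-hydroxy-5-methyl-5-(2-oxoethyl)-2-(propan-2-yl)cyclopentyl]-3-iodobut-3-en-1-yl 4-(acetyloxy)-3-methoxybenzoate, via vicinal diol 15 (not isolated)
Conditions: OsO4 (cat.), NaIO4, 2,6-lutidine, dioxane/H2O, rt
Reagents that add atoms: osmium tetroxide O=[Os](=O)(=O)=O (catalytic oxygen carrier); sodium periodate [Na+].[O-]I(=O)(=O)=O (terminal oxidant)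
Why: Lemieux–Johnson oxidation (dihydroxylation then periodate cleavage), in which the monosubstituted allyl alkene should react far faster with OsO4 than the hindered, electron-poor 2-iodoalkene.

Step 9
Reactants: 16 (1S)-1-[(1S,2R,5R)-2-hydroxy-5-methyl-5-(2-oxoethyl)-2-(propan-2-yl)cyclopentyl]-3-iodobut-3-en-1-yl 4-(acetyloxy)-3-methoxybenzoate
Product: 18 (3R,3aS,4S,7S,8aR)-3,7-dihydroxy-8a-methyl-6-methylidene-3-(propan-2-yl)decahydroazulen-4-yl 4-(acetyloxy)-3-methoxybenzoate, via alkenylchromium species 17 (not isolated)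
Conditions: CrCl2 (excess), NiCl2 (cat.), DMSO, rt, slow addition of 16 at high dilution
Reagents that add atoms: none
Why: CrCl2 reduces NiCl2 to zerovalent nickel, which inserts into the C8–I bond; transmetalation to trivalent chromium gives alkenylchromium 17, whose carbon adds to the chromium-bound C9 aldehyde (intramolecular Nozaki–Hiyama–Kishi reaction, the closest known type being closures of 2-haloallyl aldehydes to 2-methylenecycloalkanols). The seven-membered ring closes in 7-exo-trig mode at the carbonyl carbon. The new C9 centre is under substrate control: in the chair-like cycloheptane transition state built on the trans-disposed C5 and C1 arms, the chromium alkoxide should take the equatorial site away from the axial C1 methyl, which places the hydroxyl alpha (9S). The step needs chemoselectivity for the aldehyde over the two esters and the free tertiary hydroxyl, which the low basicity and carbonyl selectivity of alkenylchromium secure, and cyclisation over oligomerisation, which the vicinal trans arms on the rigid cyclopentane and high dilution favour.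

Step 10
Reactants: 18 (3R,3aS,4S,7S,8aR)-3,7-dihydroxy-8a-methyl-6-methylidene-3-(propan-2-yl)decahydroazulen-4-yl 4-(acetyloxy)-3-methoxybenzoate
Product: 19 (3R,3aS,4S,7S,8aR)-3,7-dihydroxy-8a-methyl-6-methylidene-3-(propan-2-yl)decahydroazulen-4-yl 4-hydroxy-3-methoxybenzoate
Conditions: pyrrolidine, CH2Cl2, 0 °C to rt
Reagents that add atoms: none
Why: aminolysis of the phenolic acetate, an activated aryl ester, by pyrrolidine should leave the hindered alkyl aroate and the allylic alcohol untouched.

Compound list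
1 | 3-ethoxycyclopent-2-en-1-one | CCOC1=CC(=O)CC1 | starting material
2 | bromomagnesium 3-ethoxy-1-(prop-2-en-1-yl)cyclopent-2-en-1-olate (racemic 1,2-adduct) | CCOC1=CC(CC=C)(O[Mg]Br)CC1 | intermediate
3 | 3-(prop-2-en-1-yl)cyclopent-2-en-1-one | C=CCC1=CC(=O)CC1 | intermediate
4 | dimethylaluminium (3R)-3-methyl-3-(prop-2-en-1-yl)cyclopent-1-en-1-olate | C[Al](C)OC1=C[C@](C)(CC1)CC=C | intermediate
5 | triethyl{[(3R)-3-methyl-3-(prop-2-en-1-yl)cyclopent-1-en-1-yl]oxy}silane | CC[Si](CC)(CC)OC1=C[C@](C)(CC1)CC=C | intermediate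
6 | but-3-yn-1-ol | C#CCCO | starting material
7 | 3-iodobut-3-en-1-ol | C=C(I)CCO | intermediate
8 | 3-iodobut-3-enal | C=C(I)CC=O | intermediate
9 | lithium (3R)-3-methyl-3-(prop-2-en-1-yl)cyclopent-1-en-1-olate | [Li]OC1=C[C@](C)(CC1)CC=C | intermediate
10 | chlorozinc (3R)-3-methyl-3-(prop-2-en-1-yl)cyclopent-1-en-1-olate | Cl[Zn]OC1=C[C@](C)(CC1)CC=C | intermediate
11 | (2S,3R)-2-[(1S)-1-hydroxy-3-iodobut-3-en-1-yl]-3-methyl-3-(prop-2-en-1-yl)cyclopentan-1-one | C=C(I)C[C@H](O)[C@@H]1[C@](C)(CCC1=O)CC=C | intermediate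
12 | (1R,2S,3R)-2-[(1S)-1-hydroxy-3-iodobut-3-en-1-yl]-3-methyl-1-(propan-2-yl)-3-(prop-2-en-1-yl)cyclopentan-1-ol | C=C(I)C[C@H](O)[C@@H]1[C@](C)(CC[C@@]1(O)C(C)C)CC=C | intermediate
13 | 4-(acetyloxy)-3-methoxybenzoic acid | COc1cc(C(O)=O)ccc1OC(C)=O | starting material
14 | (1S)-1-[(1S,2R,5R)-2-hydroxy-5-methyl-2-(propan-2-yl)-5-(prop-2-en-1-yl)cyclopentyl]-3-iodobut-3-en-1-yl 4-(acetyloxy)-3-methoxybenzoate | C=C(I)C[C@H](OC(=O)c1ccc(OC(C)=O)c(OC)c1)[C@@H]2[C@](C)(CC[C@@]2(O)C(C)C)CC=C | intermediate
15 | 2,3-dihydroxypropyl analogue of 14 (diol from the allyl group, mixed at the new carbinol) | C=C(I)C[C@H](OC(=O)c1ccc(OC(C)=O)c(OC)c1)[C@@H]2[C@](C)(CC[C@@]2(O)C(C)C)CC(O)CO | intermediate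
16 | (1S)-1-[(1S,2R,5R)-2-hydroxy-5-methyl-5-(2-oxoethyl)-2-(propan-2-yl)cyclopentyl]-3-iodobut-3-en-1-yl 4-(acetyloxy)-3-methoxybenzoate | C=C(I)C[C@H](OC(=O)c1ccc(OC(C)=O)c(OC)c1)[C@@H]2[C@](C)(CC[C@@]2(O)C(C)C)CC=O | intermediate
17 | dichlorochromium alkenyl species from 16 (trivalent chromium on C8 in place of iodine) | C=C([Cr](Cl)Cl)C[C@H](OC(=O)c1ccc(OC(C)=O)c(OC)c1)[C@@H]2[C@](C)(CC[C@@]2(O)C(C)C)CC=O | intermediate
18 | (3R,3aS,4S,7S,8aR)-3,7-dihydroxy-8a-methyl-6-methylidene-3-(propan-2-yl)decahydroazulen-4-yl 4-(acetyloxy)-3-methoxybenzoate | C=C1C[C@H](OC(=O)c2ccc(OC(C)=O)c(OC)c2)[C@@H]2[C@](C)(CC[C@@]2(O)C(C)C)C[C@@H]1O | intermediate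
19 | (3R,3aS,4S,7S,8aR)-3,7-dihydroxy-8a-methyl-6-methylidene-3-(propan-2-yl)decahydroazulen-4-yl 4-hydroxy-3-methoxybenzoate | C=C1C[C@H](OC(=O)c2ccc(O)c(OC)c2)[C@@H]2[C@](C)(CC[C@@]2(O)C(C)C)C[C@@H]1O | target

Total steps: 10. Longest linear sequence: 8 steps (1, 2, 5, 6, 7, 8, 9, 10).

Steps most likely to fail

Step 5. Proton transfer from the easily enolised β,γ-unsaturated aldehyde 8 to the enolate, and weak discrimination between the methyl and allyl faces at C5, may erode yield and selectivity. The fallback sets out from 1 and comes back at 12; it relays all ring stereocentres from one carbinol through a silicon tether. Methylmagnesium bromide then dilute acid should convert 1 into 3-methylcyclopent-2-en-1-one F1. Corey–Bakshi–Shibata reduction ((R)-2-methyl-CBS-oxazaborolidine, BH3·SMe2) should give (1S)-3-methylcyclopent-2-en-1-ol F2. (Bromomethyl)chlorodimethylsilane and Et3N give the (bromomethyl)dimethylsilyl ether F3. With allyltributylstannane and AIBN in hot benzene, the silylmethyl radical should close 5-exo onto C5 on the oxygen face, and the tertiary C1 radical should then be allylated on the face opposite the new ring (Keck allylation), giving the cis-fused oxasilolane F4. Tamao oxidation (H2O2, KF, KHCO3) gives the cis-hydroxymethyl cyclopentanol F5. Et3SiCl at −78 °C silylates the primary hydroxyl to give the mono-triethylsilyl ether F6, and Dess–Martin oxidation gives the cyclopentanone F7. iPrMgCl/CeCl3 should add anti to the C5 substituent to give the tertiary alcohol F8. Swern oxidation converts the primary triethylsilyl ether directly into the hydroxy aldehyde F9. Indium-mediated Barbier addition of 3-bromo-2-iodoprop-1-ene in aqueous THF, with the C4 hydroxyl chelating the aldehyde and attack on its exposed face, should then give 12.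

Step 9. The alkenylchromium may add to the wrong face of the aldehyde during the seven-membered closure, giving the C9 epimer. The fallback sets out from 18 (as a C9 epimer mixture) and comes back at 18. Dess–Martin oxidation of the allylic alcohol gives the 2-methylidene cycloheptanone F10. Corey–Bakshi–Shibata reduction, with the oxazaborolidine enantiomer that delivers hydride to the beta face, should then set C9 under reagent control.

Step 2. The ligand may discriminate the faces of a five-membered enone poorly, and the doubly allylic CH2 of 3 may be deprotonated so that the allyl alkene drifts into conjugation. The fallback sets out from 3 and comes back at 5. Corey–Bakshi–Shibata reduction of 3 should give (1S)-3-(prop-2-en-1-yl)cyclopent-2-en-1-ol F11. Hydroxyl-directed Simmons–Smith cyclopropanation (Et2Zn, CH2I2) of the allylic alcohol alkene gives the cis-cyclopropyl carbinol F12, and Dess–Martin oxidation gives the bicyclo[3.1.0]hexan-2-one F13. Lithium in liquid NH3 should cleave the cyclopropane bond external to the five-membered ring, which turns the cyclopropane CH2 into the C1 methyl and leaves the lithium enolate towards C5; Et3SiCl then silylates it to 5.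

Further compounds
F1 | step 5 | 3-methylcyclopent-2-en-1-one | CC1=CC(=O)CC1
F2 | step 5 | (1S)-3-methylcyclopent-2-en-1-ol | O[C@@H]1C=C(C)CC1
F3 | step 5 | (bromomethyl)dimethyl{[(1S)-3-methylcyclopent-2-en-1-yl]oxy}silane | BrC[Si](C)(C)O[C@@H]1C=C(C)CC1
F4 | step 5 | cis-fused oxasilolane (C4–O–SiMe2–CH2–C5), C1 methyl cis and C1 allyl trans to the ring CH2 | C1[C@@H]2[C@](C)(CC[C@@H]2O[Si]1(C)C)CC=C
F5 | step 5 | 2-(hydroxymethyl)-3-methyl-3-(prop-2-en-1-yl)cyclopentan-1-ol, hydroxymethyl cis to hydroxyl and to methyl | OC[C@@H]1[C@](C)(CC[C@@H]1O)CC=C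
F6 | step 5 | primary triethylsilyl ether of F5 | CC[Si](CC)(CC)OC[C@@H]1[C@](C)(CC[C@@H]1O)CC=C
F7 | step 5 | 3-methyl-3-(prop-2-en-1-yl)-2-{[(triethylsilyl)oxy]methyl}cyclopentan-1-one, silyloxymethyl cis to methyl | CC[Si](CC)(CC)OC[C@@H]1[C@](C)(CCC1=O)CC=C
F8 | step 5 | 3-methyl-1-(propan-2-yl)-3-(prop-2-en-1-yl)-2-{[(triethylsilyl)oxy]methyl}cyclopentan-1-ol, hydroxyl cis to silyloxymethyl and methyl | CC[Si](CC)(CC)OC[C@@H]1[C@](C)(CC[C@@]1(O)C(C)C)CC=C
F9 | step 5 | (1R,2R,5R)-2-hydroxy-5-methyl-2-(propan-2-yl)-5-(prop-2-en-1-yl)cyclopentane-1-carbaldehyde | O=C[C@@H]1[C@](C)(CC[C@@]1(O)C(C)C)CC=C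
F10 | step 9 | (3R,3aS,4S,8aR)-3-hydroxy-8a-methyl-6-methylidene-7-oxo-3-(propan-2-yl)decahydroazulen-4-yl 4-(acetyloxy)-3-methoxybenzoate | C=C1C[C@H](OC(=O)c2ccc(OC(C)=O)c(OC)c2)[C@@H]2[C@](C)(CC[C@@]2(O)C(C)C)CC1=O
F11 | step 2 | (1S)-3-(prop-2-en-1-yl)cyclopent-2-en-1-ol | O[C@@H]1C=C(CC=C)CC1
F12 | step 2 | 5-(prop-2-en-1-yl)bicyclo[3.1.0]hexan-2-ol, cyclopropane cis to hydroxyl | C1[C@@H]2[C@]1(CC[C@@H]2O)CC=C
F13 | step 2 | 5-(prop-2-en-1-yl)bicyclo[3.1.0]hexan-2-one, same cyclopropane configuration as F12 | C1[C@@H]2[C@]1(CCC2=O)CC=C
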